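## Structural features

The target is a 5-alkylresorcinol: a benzene ring with hydroxyl groups at positions 3 and 5 and, at position 1, a linear thirteen-carbon chain joined through its benzylic methylene C1. The arene is the only ring, so nothing has to be cyclised. The chain holds one stereocentre, C2, which carries the acetoxy group and is R (O > C1H2Ar > C3H2 > H); no other stereocentre stands next to it, so the task is absolute and not relative stereocontrol. C8 is a dialkyl ketone that ends in a pentyl group (C9–C13), and C3–C7 between the acetoxy carbon and the ketone are five plain methylenes. The fragile groups are the free resorcinol (electron-rich, acidic, easily oxidised), the secondary acetate (lost to hydroxide or alkoxide, and the only one of three oxygens that is acylated) and the enolisable ketone. The real difficulty is twofold: joining two functionalised ends across a stretch with no polar handle, and finishing with the aliphatic oxygen acetylated while both phenolic oxygens are free. The key step uses the inert stretch itself: the C4–C5 bond has only methylene neighbours, so it can be made by combining two unstabilised primary radicals, C4 being the α-carbon of a 4-acetoxy-5-arylpentanoic acid and C5 the α-carbon of 5-oxodecanoic acid. The acetoxy carbon C2 then lies two atoms, and the keto carbon C8 three atoms, from the respective radical centres, far enough to take no part.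

## Logic of the disconnections

**14 ⇒ 13.** Only the two phenolic O–H bonds change: both ring oxygens are acylated with the same acyl group that O2 already carries. The free resorcinol would be oxidised at an anode long before a carboxylate, and acyloxy groups are much weaker donors than hydroxy or alkoxy groups. The gain is that 13 has three esters of one kind, put on in a single operation, and no new type of protecting group. The demand on the forward step is to cleave two aryl esters beside a secondary alkyl ester and a ketone, which rests on the far better phenoxide leaving group.

**13 ⇒ 9 + 12.** The C4–C5 bond is cut homolytically and each fragment is extended by one carboxyl carbon, lost as CO2 in the forward sense. This is the bond of the C3–C7 stretch at which both radicals are simple primary alkyl radicals with no heteroatom, carbonyl or aryl group on the neighbouring carbon. The gain is full convergence: a chiral aryl acid with every oxygen function in place and an achiral C10 keto acid. Compound 9 is designed as the tris-ester for three reasons: the ring is deactivated towards the anode, the blocked O2 cannot lactonise onto the carboxyl, and all three esters come from one acylation. The forward step must favour cross- over self-coupling, the radical over the cationic pathway, and must not oxidise the ring or strip the aryl esters.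

**12 ⇒ 10 + 11.** The C8–C9 bond (acyl carbon to pentyl) is cut. A five-carbon cyclic anhydride supplies C5–C8 and the carboxyl carbon in one piece with the two ends already differentiated after ring opening. Both pieces are catalogue compounds and the branch is one step. The forward step must stop after a single addition.

**9 ⇒ 7 (through 8).** The carboxyl carbon is traced back to the internal carbon of a terminal C=C; the extra terminal CH2 is lost on cleavage. A terminal alkene is inert to organomagnesium reagents, fluoride and acylation, whereas a carboxyl or ester next to a free C2 hydroxyl would lactonise. Choosing the butenyl rather than the allyl homologue means that cleavage gives the acid directly, with no hydroboration and no alkaline peroxide that would strip aryl esters. The demand is an oxidant that cleaves the alkene and spares the ring; this is met because the ring of 7 is already a diester.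

**7 ⇒ 5 (through 6).** Three O–acyl bonds are cut and the two phenolic oxygens are returned to silyl ethers. Silyl ethers, unlike benzyl ethers, can be removed in the presence of the alkene, and the liberated phenoxides and the C2 hydroxyl can then be acylated together. One flask thus replaces a separate alcohol acylation, a hydrogenolysis and a phenol acylation. The forward step must acylate all three oxygens completely without disturbing the C2–O bond.

**5 ⇒ 3 + 4, and 4 ⇒ 2.** The bond between the aryl carbon and C1 is cut, so C1–C6 with the C2 stereocentre and the alkene arrive as one enantiopure epoxide. The stereocentre is bought, not induced, and the route avoids an enolisable arylacetaldehyde and any asymmetric reaction. The forward step needs attack at the unsubstituted epoxide carbon only, with no halide opening, and a ring whose oxygens tolerate the organomagnesium reagent 4, formed from 2 by metal insertion.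

**2 ⇒ 1.** The two O–Si bonds are cut, leading to a commercial bromo-diol. The demand is trivial: complete bis-silylation.

## Other disconnections considered

**Alternative 1:** The cut runs through the arene. The ring would be assembled from the enone A1, (R,E)-6-(tert-butyldimethylsilyloxy)heptadec-3-ene-2,12-dione, and dimethyl malonate A2.

- **Forward key step.** An alkoxide base would add A2 to the β-carbon of A1. The methyl ketone enolate would then acylate itself on one ester group (Michael addition, then Claisen-type ring closure) to give the cyclohexanedione ester A3, methyl 6-[(R)-2-(tert-butyldimethylsilyloxy)-8-oxotridecyl]-2,4-dioxocyclohexane-1-carboxylate. Ester hydrolysis, decarboxylation and dehydrogenation would follow.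
- **In favour.** This is the classical way to 5-alkylresorcinols. The 1,3-dioxygenation with the substituent at position 5 follows automatically. Two C–C bonds form in one thermodynamically driven operation from cheap reagents.
- **Against it here.**
  - A1 already contains the whole chain. Its second ketone is a competing enolate donor.
  - Its silyloxy group sits δ to the enone carbonyl, so γ-deprotonation invites vinylogous elimination.
  - Aromatising a cyclohexanedione needs oxidative or high-temperature conditions that are unkind to a ketone and to the C2 oxygen.
  - After aromatisation the silyl ether would still have to be exchanged for an acetate beside two free phenols, so the same differentiation problem returns.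
- **Comparison.** On structure, it builds a ring that the chosen plan buys. On mechanism, it is enolate chemistry under equilibrium control against a radical coupling. On step economy, A1 alone would need the stereocentre, the ketone and the enone to be assembled, so the total would probably be about twice the seven steps of the chosen plan. It is better than the chosen plan in one respect: the annulation needs no electrochemical equipment and wastes no excess partner. It is equal in the certainty of the substitution pattern.

**Alternative 2:** Three ring bonds are cut. The arene would arise from the cyclobutenone A4, (R)-1-(3-oxocyclobut-1-en-1-yl)-8-oxotridecan-2-yl acetate, and the siloxyalkyne A5, (triisopropylsiloxy)ethyne.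

- **Forward key step.** Heating would open A4 to a vinylketene. A [2+2] addition to A5 would join the ketene carbonyl carbon to the alkyne CH and the ketene α-carbon to the siloxy carbon. The new cyclobutenone would open to a dienylketene. A 6π closure would join the ketene carbon to the vinyl CH2 (a bond broken in the first opening and re-formed here), and tautomerisation would give the phenol A6, (R)-1-[3-hydroxy-5-(triisopropylsilyloxy)phenyl]-8-oxotridecan-2-yl acetate.
- **In favour.** The 1,3,5-pattern is fixed by the polarity of the ynol ether. The conditions are neutral and thermal. A6 carries the C2 acetate with the ring oxygens as hydroxyl and silyl ether, so the last step would be a fluoride desilylation that cannot touch an alkyl acetate.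
- **Against it here.**
  - A4 is a strained, nucleophile-sensitive enone. It would have to be made by ketene–alkyne cycloaddition and dehalogenation on a substrate that already holds the stereocentre, an acetate and a ketone.
  - Its acetoxy group is δ to the ring carbonyl, so vinylogous elimination is possible.
  - A5 is a moisture-sensitive reagent that has to be prepared.
  - The C3–C8 chain would still need its own assembly, which this cut does not provide.
- **Comparison.** On structure, the same ring is made late instead of bought. On mechanism, a pericyclic cascade with no redox event and no statistics stands against a radical coupling. On step economy, it is clearly longer. It is better in the end game (orthogonal silyl against acetate) and in needing no excess partner. It is equal in that neither key step touches C2.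

**Alternative 3:** The C2–O bond is cut. The acetate would come from the methyl ketone A7, (R)-3-[3,5-bis(benzyloxy)benzyl]-8-(2-pentyl-1,3-dioxolan-2-yl)octan-2-one.

- **Forward key step.** A buffered peracid would add to the acetyl carbonyl. In the tetrahedral adduct the secondary carbon would migrate to oxygen in preference to methyl and with retention, giving A8, (R)-1-[3,5-bis(benzyloxy)phenyl]-7-(2-pentyl-1,3-dioxolan-2-yl)heptan-2-yl acetate.
- **In favour.** The acetate is created as such, so no oxygen has to be differentiated. The phenols can stay as benzyl ethers to the end and be removed by hydrogenolysis, which cannot affect an alkyl acetate. The stereocentre is α to a carbonyl and could be set by auxiliary-controlled alkylation.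
- **Against it here.**
  - The stereocentre of A7 is epimerisable until the oxidation is done.
  - The C8 ketone must be carried as a ketal through the peracid step and released afterwards.
  - The bis(benzyloxy) ring is electron-rich and exposed to the peracid.
  - Migration of methyl is a minor competing path.
  - The C3–C8 chain again has to be built by some other bond formation.
- **Comparison.** On structure, both plans buy the arene; this one places the strategic bond at the stereocentre, the chosen plan two atoms away from it. On mechanism, a concerted 1,2-shift with inherent retention stands against a stereochemically innocent radical coupling. On step economy, the auxiliary sequence, methyl ketone formation, ketal handling and two deprotections would bring it to roughly twelve steps against seven. It is better in the chemoselectivity of the last step and in needing no electrolysis. It is equal in expected stereochemical fidelity.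

Key step: step 6

**Assumptions (remarks on the chemistry):**
- The chain is numbered from the benzylic carbon C1 through the acetoxy carbon C2 to the keto carbon C8 and the pentyl end C13.
- (R)-2-(But-3-en-1-yl)oxirane and pentylmagnesium bromide (ether solution) are taken as catalogue compounds of high enantiomeric and chemical purity.
- The symmetrical dimer formed from the excess keto acid in the key step is the C18 diketone octadecane-6,13-dione, the sum of two nine-carbon radicals. A C16 dione would belong to a keto acid one carbon shorter.

## Route

Step 1
Reactants: 1 5-bromobenzene-1,3-diol
Product: 2 1-bromo-3,5-bis(tert-butyldimethylsilyloxy)benzene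
Conditions: TBSCl (2.4 equiv), imidazole (5 equiv), DMF, 0 °C → rt
Reagents that add atoms: tert-butyldimethylsilyl chloride, CC(C)(C)[Si](C)(C)Cl
Why: Imidazole-promoted silylation of phenols (silyl ether formation); the silyl ethers remove the acidic protons that would destroy the organomagnesium reagent and can later be cleaved by fluoride without affecting an alkene.

Step 2
Reactants: 2 1-bromo-3,5-bis(tert-butyldimethylsilyloxy)benzene; 3 (R)-2-(but-3-en-1-yl)oxirane
Product: 5 (R)-1-[3,5-bis(tert-butyldimethylsilyloxy)phenyl]hex-5-en-2-ol, via arylmagnesium bromide 4 (not isolated)
Conditions: Mg turnings (1.3 equiv), cat. I2, THF, 45 °C; then CuI (10 mol%), −30 °C; 3 (0.85 equiv), −30 → 0 °C; aq. NH4Cl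
Reagents that add atoms: none
Why: Magnesium insertion gives the aryl Grignard reagent 4, which under CuI catalysis opens the terminal epoxide by SN2 attack at the unsubstituted carbon (copper-catalysed Grignard epoxide opening); the C–O bond at the stereocentre is not broken, so the R configuration of 3 is carried unchanged into C2 of 5.

Step 3
Reactants: 5 (R)-1-[3,5-bis(tert-butyldimethylsilyloxy)phenyl]hex-5-en-2-ol
Product: 7 (R)-1-(3,5-diacetoxyphenyl)hex-5-en-2-yl acetate, via triol 6 (not isolated)
Conditions: TBAF (2.2 equiv), THF, 0 °C; then Ac2O (6 equiv), Et3N (6 equiv), DMAP (10 mol%), 0 °C → rt
Reagents that add atoms: acetic anhydride, CC(=O)OC(C)=O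
Why: Fluoride cleaves the two aryl silyl ethers to the ammonium phenoxide of triol 6, and DMAP-catalysed acylation in the same flask esterifies both phenoxides and the secondary alcohol at once; O-acylation does not touch the C2–O bond, so configuration is retained, and the ring leaves this step deactivated for the oxidations that follow.

Step 4
Reactants: 7 (R)-1-(3,5-diacetoxyphenyl)hex-5-en-2-yl acetate
Product: 9 (R)-4-acetoxy-5-(3,5-diacetoxyphenyl)pentanoic acid, via aldehyde 8 (not isolated)
Conditions: O3/O2, MeCN–H2O (9:1), 0 °C, to consumption of 7, N2 purge; then NaClO2 (3 equiv), NaH2PO4 (pH ca. 4), 30% H2O2 (1.5 equiv), 0 °C → rt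
Reagents that add atoms: ozone, [O-][O+]=O; water, O; sodium chlorite, [Na+].[O-]Cl=O
Why: Ozonolysis of the terminal alkene in wet acetonitrile, where water intercepts the carbonyl oxide and delivers aldehyde 8 without a reductive work-up, is followed in the same pot by chlorite (Pinnick-type) oxidation with H2O2 as hypochlorite scavenger; the alkene is far more reactive towards ozone than the diacetoxy-substituted ring, the weakly acidic chlorite stage spares all three acetates, and the acid is formed with O2 already acetylated so it cannot lactonise.

Step 5
Reactants: 10 glutaric anhydride; 11 pentylmagnesium bromide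
Product: 12 5-oxodecanoic acid
Conditions: 10 (1.5 equiv), THF, −78 °C; 11 (2.0 M in Et2O, 1.0 equiv) added slowly; −78 → −20 °C; 1 M HCl
Reagents that add atoms: none
Why: Acylation of a Grignard reagent by a cyclic anhydride: ring opening gives the magnesium carboxylate of the keto acid, and its negative charge, the low temperature and the excess of anhydride disfavour a second addition; acid work-up liberates 12.

Step 6
Reactants: 9 (R)-4-acetoxy-5-(3,5-diacetoxyphenyl)pentanoic acid; 12 5-oxodecanoic acid
Product: 13 (R)-1-(3,5-diacetoxyphenyl)-8-oxotridecan-2-yl acetate
Conditions: 9 (1 equiv), 12 (6 equiv, premixed with KOH, 5 mol% of total acid), MeOH, undivided cell, smooth Pt anode and Pt cathode, constant current ca. 0.25 A cm−2, 15–25 °C, ca. 1.3 F per mol of acid, stopped while still weakly acidic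
Reagents that add atoms: none
Why: Mixed Kolbe electrolysis: both carboxylates are discharged at the platinum anode, each acyloxy radical loses CO2, and the primary radicals •CH2CH2CH(OAc)CH2Ar (C4) and •CH2CH2CH2C(=O)C5H11 (C5) combine in the adsorbed layer to form the C4–C5 bond, while protons are reduced to H2 at the cathode. The closest known reaction type is the crossed Kolbe coupling of an O-acylated hydroxy acid with a keto acid used in excess. No ring is closed and no stereocentre is created; the existing centre C2 is two atoms from the radical carbon, takes no part and keeps its R configuration. Cross- over self-coupling cannot be steered chemically and is secured by stoichiometry: with a six-fold excess of 12 nearly every radical from 9 should meet a radical from 12, and the by-products (octadecane-6,13-dione from 12, CO2, H2) are non-polar or volatile and should be easy to remove. The radical pathway is favoured over carbocation formation by unstabilised primary radicals with no α-heteroatom or aryl group, by smooth platinum, by high current density and by a weakly acidic, only slightly neutralised methanolic medium. Chemoselectivity at the anode rests on the triacetate design: acyloxy groups make the ring a much poorer donor than a free or alkylated resorcinol, so the carboxylate layer should be discharged first. Because the base is premixed with 12 and the run is ended while still acidic, no methoxide should build up to strip the aryl acetates.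

Step 7
Reactants: 13 (R)-1-(3,5-diacetoxyphenyl)-8-oxotridecan-2-yl acetate
Product: 14 (R)-1-(3,5-dihydroxyphenyl)-8-oxotridecan-2-yl acetate
Conditions: NH4OAc (8 equiv), MeOH–H2O (4:1), rt
Reagents that add atoms: none
Why: Chemoselective solvolysis (transesterification) of aryl esters: phenoxide is a far better leaving group than a secondary alkoxide, so the nearly neutral ammonium acetate buffer should remove both phenolic acetates while the C2 acetate and the ketone stay; no bond to C2 is broken, so the R configuration is kept.

## Compound list

1 | 5-bromobenzene-1,3-diol (5-bromoresorcinol) | Oc1cc(O)cc(Br)c1 | starting material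
2 | 1-bromo-3,5-bis(tert-butyldimethylsilyloxy)benzene | CC(C)(C)[Si](C)(C)Oc1cc(Br)cc(O[Si](C)(C)C(C)(C)C)c1 | intermediate
3 | (R)-2-(but-3-en-1-yl)oxirane [(R)-1,2-epoxyhex-5-ene] | C=CCC[C@@H]1CO1 | starting material
4 | [3,5-bis(tert-butyldimethylsilyloxy)phenyl]magnesium bromide | CC(C)(C)[Si](C)(C)Oc1cc([Mg]Br)cc(O[Si](C)(C)C(C)(C)C)c1 | intermediate (not isolated)
5 | (R)-1-[3,5-bis(tert-butyldimethylsilyloxy)phenyl]hex-5-en-2-ol | C=CCC[C@H](Cc1cc(O[Si](C)(C)C(C)(C)C)cc(O[Si](C)(C)C(C)(C)C)c1)O | intermediate
6 | (R)-5-(2-hydroxyhex-5-en-1-yl)benzene-1,3-diol | C=CCC[C@H](Cc1cc(O)cc(O)c1)O | intermediate (not isolated)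
7 | (R)-1-(3,5-diacetoxyphenyl)hex-5-en-2-yl acetate | C=CCC[C@H](Cc1cc(OC(C)=O)cc(OC(C)=O)c1)OC(C)=O | intermediate
8 | (R)-1-(3,5-diacetoxyphenyl)-5-oxopentan-2-yl acetate | O=CCC[C@H](Cc1cc(OC(C)=O)cc(OC(C)=O)c1)OC(C)=O | intermediate (not isolated)
9 | (R)-4-acetoxy-5-(3,5-diacetoxyphenyl)pentanoic acid | OC(=O)CC[C@H](Cc1cc(OC(C)=O)cc(OC(C)=O)c1)OC(C)=O | intermediate (precursor of the key step)
10 | glutaric anhydride (oxane-2,6-dione) | O=C1CCCC(=O)O1 | starting material
11 | pentylmagnesium bromide | CCCCC[Mg]Br | starting material
12 | 5-oxodecanoic acid | CCCCCC(=O)CCCC(=O)O | intermediate
13 | (R)-1-(3,5-diacetoxyphenyl)-8-oxotridecan-2-yl acetate | CCCCCC(=O)CCCCC[C@H](Cc1cc(OC(C)=O)cc(OC(C)=O)c1)OC(C)=O | intermediate (product of the key step)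
14 | (R)-1-(3,5-dihydroxyphenyl)-8-oxotridecan-2-yl acetate | CCCCCC(=O)CCCCC[C@H](Cc1cc(O)cc(O)c1)OC(C)=O | target

## Step count and least certain steps

Total: 7 steps. Longest linear sequence: 6 steps (steps 1, 2, 3, 4, 6 and 7; 1 → 2 → 5 → 7 → 9 → 13 → 14). Step 5 is a one-step branch.

**Step 6 (key step).**
- What may go wrong: oxidation of the aromatic ring at the anode, or loss of aryl acetates in the alkaline layer at the cathode. Either would foul the electrodes and lower current efficiency. Part of 9 may also be lost to self-coupling or to the cationic pathway (alkene or methyl ether formation) if the current density or the acidity drifts.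
- Fallback: set out from 7 and return at 13.
  - Cross-metathesis of 7 with racemic non-1-en-4-ol (3 equiv), a catalogue compound, using second-generation Grubbs catalyst (H2IMes)(PCy3)Cl2Ru=CHPh in CH2Cl2 at 40 °C should give (2R)-1-(3,5-diacetoxyphenyl)-8-hydroxytridec-5-en-2-yl acetate F1 as a mixture of alkene isomers and C8 epimers.
  - Hydrogenation (H2, Pd/C, EtOAc) should give (2R)-1-(3,5-diacetoxyphenyl)-8-hydroxytridecan-2-yl acetate F2.
  - Oxidation of the C8 carbinol with Dess–Martin periodinane (CH2Cl2, NaHCO3) would remove the irrelevant C8 centre and give 13.

**Step 2.**
- What may go wrong: sluggish or incomplete magnesium insertion with biaryl formation, and competing opening of the epoxide by halide from the magnesium salts instead of by the aryl group.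
- Fallback: set out from 2 and return at 5, with the stereocentre drawn from (S)-epichlorohydrin and the chain completed in a second C–C bond formation.
  - Bromine–lithium exchange (n-BuLi, THF, −78 °C) would give [3,5-bis(tert-butyldimethylsilyloxy)phenyl]lithium F3.
  - With BF3·OEt2 and (S)-epichlorohydrin at −78 °C it should open the epoxide at its CH2 to give (S)-1-[3,5-bis(tert-butyldimethylsilyloxy)phenyl]-3-chloropropan-2-ol F4.
  - NaH (THF, 0 °C) would close this to (S)-2-[3,5-bis(tert-butyldimethylsilyloxy)benzyl]oxirane F5.
  - Allylmagnesium chloride with CuI (cat.) at −30 °C would open F5 at the terminal carbon to give 5. The descriptor changes from S to R only because the priorities of the two carbon substituents are exchanged.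

**Step 4.**
- What may go wrong: over-oxidation, that is attack of ozone on the ring after the alkene is consumed, or ring chlorination by hypochlorous acid before the scavenger intercepts it. Peroxidic intermediates may also break down incompletely.
- Fallback: set out from 7 and return at 9, without ozone.
  - Dihydroxylation (OsO4 1 mol%, NMO, acetone–H2O) should give (2R)-1-(3,5-diacetoxyphenyl)-5,6-dihydroxyhexan-2-yl acetate F6 as a C5-epimer mixture.
  - Glycol cleavage with NaIO4 (THF–H2O) would give aldehyde 8, this time isolated.
  - Chlorite oxidation (NaClO2, NaH2PO4, 2-methylbut-2-ene, t-BuOH–H2O) would give 9.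

**Step 5.**
- What may go wrong: a second addition of the Grignard reagent to the newly formed ketone, or attack at both carbonyl groups, which lowers the yield of an acid needed in six-fold excess.
- Fallback: set out from 10 and return at 12.
  - Ring opening of 10 with N,O-dimethylhydroxylamine hydrochloride and Et3N in CH2Cl2 should give 5-[methoxy(methyl)amino]-5-oxopentanoic acid F7.
  - Treatment with 11 (2.2 equiv, THF, 0 °C; the first equivalent deprotonates the acid) gives a chelated tetrahedral adduct that cannot add a second time. It collapses on HCl work-up to 12 (Weinreb ketone synthesis).

**Step 7.**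
- What may go wrong: over-cleavage, that is slow loss of the secondary acetate while the second aryl acetate is still being removed, or incomplete removal of the second aryl acetate if the reaction is stopped early.
- Fallback: set out from 13 (or from any over-cleaved material) and return at 14.
  - Exhaustive methanolysis (K2CO3, MeOH, rt) would give (R)-1-(3,5-dihydroxyphenyl)-2-hydroxytridecan-8-one F8.
  - Acid-catalysed esterification of the aliphatic hydroxyl (AcOH, cat. TsOH, 50 °C; Fischer esterification) would give 14. Phenols are not esterified at a useful rate under these conditions, and the C2–O bond is not broken.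

## Further compounds

F1 | step 6 | (2R,5E)-1-(3,5-diacetoxyphenyl)-8-hydroxytridec-5-en-2-yl acetate (E isomer drawn; alkene-isomer and C8-epimer mixture) | CCCCCC(O)C/C=C/CC[C@H](Cc1cc(OC(C)=O)cc(OC(C)=O)c1)OC(C)=O
F2 | step 6 | (2R)-1-(3,5-diacetoxyphenyl)-8-hydroxytridecan-2-yl acetate (C8-epimer mixture) | CCCCCC(O)CCCCC[C@H](Cc1cc(OC(C)=O)cc(OC(C)=O)c1)OC(C)=O
F3 | step 2 | [3,5-bis(tert-butyldimethylsilyloxy)phenyl]lithium | [Li]c1cc(O[Si](C)(C)C(C)(C)C)cc(O[Si](C)(C)C(C)(C)C)c1
F4 | step 2 | (S)-1-[3,5-bis(tert-butyldimethylsilyloxy)phenyl]-3-chloropropan-2-ol | ClC[C@H](Cc1cc(O[Si](C)(C)C(C)(C)C)cc(O[Si](C)(C)C(C)(C)C)c1)O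
F5 | step 2 | (S)-2-[3,5-bis(tert-butyldimethylsilyloxy)benzyl]oxirane | C1[C@H](Cc2cc(O[Si](C)(C)C(C)(C)C)cc(O[Si](C)(C)C(C)(C)C)c2)O1
F6 | step 4 | (2R)-1-(3,5-diacetoxyphenyl)-5,6-dihydroxyhexan-2-yl acetate (C5-epimer mixture) | OCC(O)CC[C@H](Cc1cc(OC(C)=O)cc(OC(C)=O)c1)OC(C)=O
F7 | step 5 | 5-[methoxy(methyl)amino]-5-oxopentanoic acid | CON(C)C(=O)CCCC(=O)O
F8 | step 7 | (R)-1-(3,5-dihydroxyphenyl)-2-hydroxytridecan-8-one | CCCCCC(=O)CCCCC[C@H](Cc1cc(O)cc(O)c1)O
A1 | alternative 1 | (R,E)-6-(tert-butyldimethylsilyloxy)heptadec-3-ene-2,12-dione | CCCCCC(=O)CCCCC[C@H](C/C=C/C(C)=O)O[Si](C)(C)C(C)(C)C
A2 | alternative 1 | dimethyl malonate | COC(=O)CC(=O)OC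
A3 | alternative 1 | methyl 6-[(R)-2-(tert-butyldimethylsilyloxy)-8-oxotridecyl]-2,4-dioxocyclohexane-1-carboxylate | CCCCCC(=O)CCCCC[C@H](CC1CC(=O)CC(=O)C1C(=O)OC)O[Si](C)(C)C(C)(C)C
A4 | alternative 2 | (R)-1-(3-oxocyclobut-1-en-1-yl)-8-oxotridecan-2-yl acetate | CCCCCC(=O)CCCCC[C@H](CC1=CC(=O)C1)OC(C)=O
A5 | alternative 2 | (triisopropylsiloxy)ethyne | C#CO[Si](C(C)C)(C(C)C)C(C)C
A6 | alternative 2 | (R)-1-[3-hydroxy-5-(triisopropylsilyloxy)phenyl]-8-oxotridecan-2-yl acetate | CCCCCC(=O)CCCCC[C@H](Cc1cc(O)cc(O[Si](C(C)C)(C(C)C)C(C)C)c1)OC(C)=O
A7 | alternative 3 | (R)-3-[3,5-bis(benzyloxy)benzyl]-8-(2-pentyl-1,3-dioxolan-2-yl)octan-2-one | CCCCCC1(OCCO1)CCCCC[C@H](Cc2cc(OCc3ccccc3)cc(OCc3ccccc3)c2)C(C)=O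
A8 | alternative 3 | (R)-1-[3,5-bis(benzyloxy)phenyl]-7-(2-pentyl-1,3-dioxolan-2-yl)heptan-2-yl acetate | CCCCCC1(OCCO1)CCCCC[C@H](Cc2cc(OCc3ccccc3)cc(OCc3ccccc3)c2)OC(C)=O
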